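**Plan**

- Numbering follows isochromene: ring A is O2, C1, C8a, C4a, C4, C3 (heptyl); ring B is C4a, C5, C6 (C=O), C7 (CH3, O-decanoyl), C8 (C=O), C8a.
- Enabling feature: in ring B the C4a=C5 double bond is α,β to the C6 ketone, and C4a is also the carbonyl-derived carbon of ring A. This is the retron of an aldol condensation between a C5 methyl ketone and the C4 carbonyl of a 2,3-dihydropyran-4-one.
- Retrosynthetic cuts, in order: the C1=C8a unsaturation (dehydrogenation); C4a=C5 (aldol condensation, opens ring B); the C6 ketone back to a silylated carbinol; the decanoate C–O bond; C8–C8a (Claisen acylation); C6–C7 (lactate enolate plus acetaldehyde).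
- Forward: ring A is made first from 1-nonyne (ynone, oxa-Michael closure). Its C3 enolate is acylated by a lactic-acid dioxolanone, the tertiary oxygen is esterified before the methyl ketone is unmasked, ring B is closed, and the C1=C8a bond comes last.
- Stereochemistry: the only stereocentre, C7 (R), comes from (S)-lactic acid by self-regeneration of stereocentres through the cis pivalaldehyde acetal (acetaldehyde enters anti to tert-butyl, net retention). It is quaternary from step 5 on and no later step can invert it.

Key step: step 10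

Remark: the silyloxy-bearing carbon that becomes the C6 ketone and the enolisable ring-fusion carbon (pyranone C3, later C8a) are carried as epimer mixtures and left undefined in the SMILES; 3-(tert-butyldimethylsilyloxy)propanal is taken as a purchasable aldehyde.

**Route**

Step 1
Reactants: 1 1-nonyne; 2 3-(tert-butyldimethylsilyloxy)propanal
Product: 4 racemic 1-(tert-butyldimethylsilyloxy)dodec-4-yn-3-ol, via lithium nonynide 3 (not isolated)
Conditions: n-BuLi, THF, −78 °C; then 2, −78 → 0 °C; AcOH quench
Reagents that add atoms: none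
Why: Alkynylation of an aldehyde with a lithium acetylide is a standard C–C bond formation, and the racemic carbinol centre it creates is erased by the oxidation in step 2.

Step 2
Reactants: 4 racemic 1-(tert-butyldimethylsilyloxy)dodec-4-yn-3-ol
Product: 5 1-(tert-butyldimethylsilyloxy)dodec-4-yn-3-one
Conditions: Dess–Martin periodinane, CH2Cl2, 0 °C → rt
Reagents that add atoms: none
Why: Dess–Martin oxidation of a propargylic alcohol to the ynone is mild enough to leave the silyl ether and the triple bond untouched.

Step 3
Reactants: 5 1-(tert-butyldimethylsilyloxy)dodec-4-yn-3-one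
Product: 7 6-heptyl-2,3-dihydro-4H-pyran-4-one, via hydroxy ynone 6 (not isolated)
Conditions: TsOH·H2O (0.2 equiv), MeOH, rt → 50 °C
Reagents that add atoms: none
Why: Acidic methanolysis frees the primary alcohol, which should close ring A by 6-endo-dig oxa-Michael addition to the ynone (directly, or through the methanol adduct by addition–elimination), the usual cycloisomerisation of β-hydroxy ynones to 2,3-dihydropyran-4-ones.

Step 4
Reactants: 8 (S)-lactic acid; 9 pivalaldehyde
Product: 10 (2S,5S)-2-tert-butyl-5-methyl-1,3-dioxolan-4-one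
Conditions: TsOH·H2O (cat.), H2SO4 (cat.), pentane, reflux, Dean–Stark; crystallisation from pentane/Et2O, −78 °C
Reagents that add atoms: none
Why: Acid-catalysed acetalisation of the α-hydroxy acid is expected to favour the cis acetal, whose new centre C2 is set under control of the lactate centre and which low-temperature crystallisation should deliver as one diastereomer.

Step 5
Reactants: 10 (2S,5S)-2-tert-butyl-5-methyl-1,3-dioxolan-4-one; 11 acetaldehyde
Product: 14 (2S,5R)-2-tert-butyl-5-methyl-5-[1-(triethylsilyloxy)ethyl]-1,3-dioxolan-4-one, via dioxolanone enolate 12 (not isolated), via lithium aldolate 13 (not isolated)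
Conditions: LiN(i-Pr)2, THF, −78 °C; then 11, −78 °C; then Et3SiOSO2CF3, −78 → −40 °C
Reagents that add atoms: triethylsilyl trifluoromethanesulfonate, CC[Si](CC)(CC)OS(=O)(=O)C(F)(F)F
Why: Aldol addition of the chiral lactone enolate (self-regeneration of stereocentres): acetaldehyde should approach the planar enolate anti to the tert-butyl group, so the new C–C bond replaces the former C–H with retention and the quaternary centre becomes (5R), while silylation of the aldolate in the same flask blocks retro-aldol cleavage.

Step 6
Reactants: 7 6-heptyl-2,3-dihydro-4H-pyran-4-one; 14 (2S,5R)-2-tert-butyl-5-methyl-5-[1-(triethylsilyloxy)ethyl]-1,3-dioxolan-4-one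
Product: 16 6-heptyl-3-[(2R)-2-hydroxy-2-methyl-3-(triethylsilyloxy)butanoyl]-2,3-dihydro-4H-pyran-4-one, via pyranone enolate 15 (not isolated)
Conditions: 7 (1.3 equiv), LiN(i-Pr)2 (1.25 equiv), THF, −78 °C; then 14, −78 → −40 °C; AcOH, then pH 7 phosphate buffer
Reagents that add atoms: none
Why: Crossed Claisen acylation in which the kinetic C3 (α′) enolate of the vinylogous ester adds to the acetal-activated lactone carbonyl, collapse of the adduct releasing pivalaldehyde and a tertiary alkoxide that is quenched internally by the acidic diketone proton (so no free alkoxide persists beside the silyl ether), with a neutral work-up to avoid acid-driven closure of the α′-hydroxy-1,3-diketone to a 3(2H)-furanone.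

Step 7
Reactants: 16 6-heptyl-3-[(2R)-2-hydroxy-2-methyl-3-(triethylsilyloxy)butanoyl]-2,3-dihydro-4H-pyran-4-one; 17 decanoyl chloride
Product: 19 (2R)-1-(6-heptyl-4-oxo-3,4-dihydro-2H-pyran-3-yl)-2-methyl-1-oxo-3-(triethylsilyloxy)butan-2-yl decanoate, via dilithium salt 18 (not isolated)
Conditions: LiN(SiMe3)2 (2.1 equiv), THF, −78 °C; then 17 (1.05 equiv), −78 °C; AcOH, −78 °C
Reagents that add atoms: none
Why: O-Acylation of a lithium alkoxide with an acid chloride: in the dianion the chelated diketonate is the weaker nucleophile, so the single equivalent of acid chloride should be taken by the more basic tertiary alkoxide, which also overcomes the hindrance of the neutral alcohol, while −78 °C keeps the triethylsilyl group from shifting between the vicinal oxygens.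

Step 8
Reactants: 19 (2R)-1-(6-heptyl-4-oxo-3,4-dihydro-2H-pyran-3-yl)-2-methyl-1-oxo-3-(triethylsilyloxy)butan-2-yl decanoate
Product: 20 (2R)-1-(6-heptyl-4-oxo-3,4-dihydro-2H-pyran-3-yl)-3-hydroxy-2-methyl-1-oxobutan-2-yl decanoate
Conditions: HF·pyridine, pyridine, THF, 0 °C → rt
Reagents that add atoms: none
Why: Fluoride-mediated desilylation under buffered, weakly acidic conditions should spare the tertiary ester and the ring enol ether and disfavour 1,2-acyl migration to the freed secondary hydroxyl.

Step 9
Reactants: 20 (2R)-1-(6-heptyl-4-oxo-3,4-dihydro-2H-pyran-3-yl)-3-hydroxy-2-methyl-1-oxobutan-2-yl decanoate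
Product: 21 (2R)-1-(6-heptyl-4-oxo-3,4-dihydro-2H-pyran-3-yl)-2-methyl-1,3-dioxobutan-2-yl decanoate
Conditions: Dess–Martin periodinane (1.3 equiv), CH2Cl2, 0 °C → rt
Reagents that add atoms: none
Why: Dess–Martin oxidation of the secondary alcohol gives the methyl ketone under the neutral conditions routinely used to prepare 1,3-diketones, so the enolised diketone, the tertiary ester and the quaternary centre should survive.

Step 10
Reactants: 21 (2R)-1-(6-heptyl-4-oxo-3,4-dihydro-2H-pyran-3-yl)-2-methyl-1,3-dioxobutan-2-yl decanoate
Product: 23 (7R)-3-heptyl-7-methyl-6,8-dioxo-6,7,8,8a-tetrahydro-1H-isochromen-7-yl decanoate, via ketol 22 (not isolated)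
Conditions: TsOH·H2O (0.3 equiv), benzene, reflux, Dean–Stark
Reagents that add atoms: none
Why: Under acid the methyl ketone can enolise only toward C5 (C7 is quaternary), and this enol adds to the protonated C4a carbonyl of ring A in whichever diketone tautomer leaves that carbon as a carbonyl; ketol 22 then ionises readily, because the cation at C4a is stabilised by the C3=C4 enol ether, and loss of a C5 proton gives the C4a=C5 bond conjugated with both the C6 ketone and the ring oxygen. The closest known reactions are the acid-catalysed cyclodehydration of 1,5-diketones (the ring-closing half of a Robinson annulation) and the aldol cyclisations of enolised polyketide-type triketones, in which the acceptor carbonyl likewise belongs to a 1,3-dicarbonyl unit. Ring B closes in the 6-(enolexo)-exo-trig mode, and the only other carbon–carbon closure, C8a onto C6, would give a four-membered ring. No lasting stereocentre is created: C4a becomes trigonal, C8a stays enolisable and is removed in step 11, and C7, being quaternary and non-enolisable, keeps the lactate-derived configuration. The step needs C-attack by C5 rather than O-cyclisation or acyl transfer, and substrate and medium secure this: the tertiary oxygen is already esterified, so the acid-driven 3(2H)-furanone closure of an α′-hydroxy-1,3-diketone cannot occur; no enolate is formed, so the decanoyl group cannot shift from oxygen to C5 (Baker–Venkataraman-type transfer); and no amine is present that could open the vinylogous ester at C3.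

Step 11
Reactants: 23 (7R)-3-heptyl-7-methyl-6,8-dioxo-6,7,8,8a-tetrahydro-1H-isochromen-7-yl decanoate
Product: 24 (7R)-3-heptyl-7-methyl-6,8-dioxo-7,8-dihydro-6H-isochromen-7-yl decanoate
Conditions: DDQ (1.1 equiv), 1,4-dioxane, rt
Reagents that add atoms: none
Why: Quinone dehydrogenation: DDQ should abstract hydride from C1, which is α to the ring oxygen and allylic to the C8/C8a enol, and loss of the enol proton from the resulting hydroxy-isochromenylium ion gives the C1=C8a bond, as in the known dehydrogenation of enolisable 1,3-dicarbonyl compounds, without touching any bond at C7.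

**Compound list**

1 | 1-nonyne | CCCCCCCC#C | starting material
2 | 3-(tert-butyldimethylsilyloxy)propanal | CC(C)(C)[Si](C)(C)OCCC=O | starting material
3 | lithium non-1-yn-1-ide | [Li+].[C-]#CCCCCCCC | intermediate
4 | racemic 1-(tert-butyldimethylsilyloxy)dodec-4-yn-3-ol | CCCCCCCC#CC(O)CCO[Si](C)(C)C(C)(C)C | intermediate
5 | 1-(tert-butyldimethylsilyloxy)dodec-4-yn-3-one | CCCCCCCC#CC(=O)CCO[Si](C)(C)C(C)(C)C | intermediate
6 | 1-hydroxydodec-4-yn-3-one | CCCCCCCC#CC(=O)CCO | intermediate
7 | 6-heptyl-2,3-dihydro-4H-pyran-4-one | CCCCCCCC1=CC(=O)CCO1 | intermediate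
8 | (S)-lactic acid | C[C@H](O)C(=O)O | starting material
9 | pivalaldehyde (2,2-dimethylpropanal) | CC(C)(C)C=O | starting material
10 | (2S,5S)-2-tert-butyl-5-methyl-1,3-dioxolan-4-one (cis) | C[C@@H]1O[C@H](C(C)(C)C)OC1=O | intermediate
11 | acetaldehyde | CC=O | starting material
12 | lithium (2S)-2-tert-butyl-5-methyl-1,3-dioxol-4-olate | CC1=C([O-])O[C@@H](C(C)(C)C)O1.[Li+] | intermediate
13 | lithium 1-[(2S,4R)-2-tert-butyl-4-methyl-5-oxo-1,3-dioxolan-4-yl]ethan-1-olate (carbinol epimers) | C[C@]1(C(C)[O-])O[C@H](C(C)(C)C)OC1=O.[Li+] | intermediate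
14 | (2S,5R)-2-tert-butyl-5-methyl-5-[1-(triethylsilyloxy)ethyl]-1,3-dioxolan-4-one (carbinol epimers; methyl cis to tert-butyl) | C[C@]1(C(C)O[Si](CC)(CC)CC)O[C@H](C(C)(C)C)OC1=O | intermediate
15 | lithium 6-heptyl-2H-pyran-4-olate | CCCCCCCC1=CC([O-])=CCO1.[Li+] | intermediate
16 | 6-heptyl-3-[(2R)-2-hydroxy-2-methyl-3-(triethylsilyloxy)butanoyl]-2,3-dihydro-4H-pyran-4-one (enolised diketone) | CCCCCCCC1=CC(=O)C(CO1)C(=O)[C@](C)(O)C(C)O[Si](CC)(CC)CC | intermediate
17 | decanoyl chloride | CCCCCCCCCC(Cl)=O | starting material
18 | dilithium alkoxide–enolate of 16 | [Li+].[Li+].CCCCCCCC1=CC(=O)C(CO1)=C([O-])[C@](C)([O-])C(C)O[Si](CC)(CC)CC | intermediate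
19 | (2R)-1-(6-heptyl-4-oxo-3,4-dihydro-2H-pyran-3-yl)-2-methyl-1-oxo-3-(triethylsilyloxy)butan-2-yl decanoate | CCCCCCCCCC(=O)O[C@@](C)(C(=O)C1COC(CCCCCCC)=CC1=O)C(C)O[Si](CC)(CC)CC | intermediate
20 | (2R)-1-(6-heptyl-4-oxo-3,4-dihydro-2H-pyran-3-yl)-3-hydroxy-2-methyl-1-oxobutan-2-yl decanoate | CCCCCCCCCC(=O)O[C@@](C)(C(=O)C1COC(CCCCCCC)=CC1=O)C(C)O | intermediate
21 | (2R)-1-(6-heptyl-4-oxo-3,4-dihydro-2H-pyran-3-yl)-2-methyl-1,3-dioxobutan-2-yl decanoate | CC(=O)[C@@](C)(OC(=O)CCCCCCCCC)C(=O)C1COC(CCCCCCC)=CC1=O | intermediate
22 | (7R)-3-heptyl-4a-hydroxy-7-methyl-6,8-dioxo-4a,5,6,7,8,8a-hexahydro-1H-isochromen-7-yl decanoate (C4a, C8a undefined) | CCCCCCCCCC(=O)O[C@]1(C)C(=O)CC2(O)C=C(CCCCCCC)OCC2C1=O | intermediate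
23 | (7R)-3-heptyl-7-methyl-6,8-dioxo-6,7,8,8a-tetrahydro-1H-isochromen-7-yl decanoate (C8a epimers) | CCCCCCCCCC(=O)O[C@]1(C)C(=O)C=C2C=C(CCCCCCC)OCC2C1=O | intermediate
24 | (7R)-3-heptyl-7-methyl-6,8-dioxo-7,8-dihydro-6H-isochromen-7-yl decanoate | CCCCCCCCCC(=O)O[C@]1(C)C(=O)C=C2C=C(CCCCCCC)OC=C2C1=O | target

**Step count and risks**

Total: 11 steps. Longest linear sequence: 9 steps (steps 1–3 and 6–11, from 1-nonyne); the lactic acid branch (steps 4–5) joins at step 6.

Steps most likely to fail:

Step 10. The enolised C8/C4a diketone may hold C4a as an enol carbon, so that ring closure stalls and slow acid-mediated degradation of the vinylogous ester takes over. The fallback blocks C8a with a group that later also delivers the C1=C8a bond. It leaves the route at 21: PhSeCl and pyridine in CH2Cl2 at 0 °C should selenenylate the diketone carbon to give the C8a-phenylselanyl triketone F1, in which C4a can only be a ketone. The same acid-mediated aldol condensation (TsOH·H2O, benzene, reflux) should then give the 8a-phenylselanyl bicycle F2. Oxidation with H2O2 in CH2Cl2 at 0 °C and selenoxide syn-elimination toward the C1 hydrogens would give 24 directly, so the branch rejoins at 24 without passing through 23.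

Step 6. Addition of the enolate to the neopentyl-type lactone carbonyl may be slower than proton transfer or than capture of the enolate by liberated pivalaldehyde. The fallback replaces the acyl donor by an aldehyde and corrects the oxidation level afterwards. It leaves the route at 14: LiAlH4 in THF at 0 °C should give the diol F3; SO3·pyridine, DMSO and i-Pr2NEt (Parikh–Doering oxidation) should oxidise only the primary hydroxyl to the α-hydroxy aldehyde F4; addition of enolate 15 (2 equiv, THF, −78 °C) should give the aldol diol F5; and Dess–Martin periodinane (1 equiv) should oxidise its secondary carbinol, returning to the route at 16.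

Step 7. The acid chloride may be taken by the diketonate instead of the alkoxide, or the silyl group may shift to the tertiary alkoxide so that the ester ends up on the secondary oxygen. The fallback gives up site selection in the acylation and obtains it in a cleavage. It leaves the route at 16: excess decanoyl chloride (3 equiv), Et3N and DMAP in CH2Cl2 at rt (no alkoxide, hence no silyl shift) should acylate both the enol and the tertiary hydroxyl to give the enol ester–ester F6. Its vinylogous anhydride linkage should then be cleaved selectively by MeOH/Et3N at 0 °C, returning to the route at 19.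

**Further compounds**

F1 | step 10 | (2R)-1-[6-heptyl-4-oxo-3-(phenylselanyl)-3,4-dihydro-2H-pyran-3-yl]-2-methyl-1,3-dioxobutan-2-yl decanoate | CC(=O)[C@@](C)(OC(=O)CCCCCCCCC)C(=O)C1([Se]c2ccccc2)COC(CCCCCCC)=CC1=O
F2 | step 10 | (7R)-3-heptyl-7-methyl-6,8-dioxo-8a-(phenylselanyl)-6,7,8,8a-tetrahydro-1H-isochromen-7-yl decanoate | CCCCCCCCCC(=O)O[C@]1(C)C(=O)C=C2C=C(CCCCCCC)OCC2([Se]c3ccccc3)C1=O
F3 | step 6 | (2S)-2-methyl-3-(triethylsilyloxy)butane-1,2-diol | OC[C@](C)(O)C(C)O[Si](CC)(CC)CC
F4 | step 6 | (2R)-2-hydroxy-2-methyl-3-(triethylsilyloxy)butanal | O=C[C@](C)(O)C(C)O[Si](CC)(CC)CC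
F5 | step 6 | 6-heptyl-3-[(2S)-1,2-dihydroxy-2-methyl-3-(triethylsilyloxy)butyl]-2,3-dihydro-4H-pyran-4-one | CCCCCCCC1=CC(=O)C(CO1)C(O)[C@](C)(O)C(C)O[Si](CC)(CC)CC
F6 | step 7 | (2R)-1-(decanoyloxy)-1-(6-heptyl-4-oxo-2H-pyran-3(4H)-ylidene)-2-methyl-3-(triethylsilyloxy)butan-2-yl decanoate | CCCCCCCC1=CC(=O)C(CO1)=C(OC(=O)CCCCCCCCC)[C@](C)(OC(=O)CCCCCCCCC)C(C)O[Si](CC)(CC)CC
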